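The route rests on disconnecting the C3'–C3''' bond between the two B rings. Because this bond is flanked by the 4'- and 4'''-oxygens, the biaryl is a 2,2'-biphenol whose two oxygens can share one silicon atom. In the key step a di-tert-butylsilyl bis(aryl) ether, carrying 5,7-di-O-benzylapigenin on one oxygen and 2-bromo-4-chlorophenol on the other, undergoes palladium-catalysed intramolecular C–H arylation, forging the biaryl bond and a dibenzo-dioxasilepine in one operation. The surviving chloride becomes a boronic acid, which a rhodium-catalysed enantioselective 1,4-addition to 5,7-bis(benzyloxy)chromone converts into the (2S)-flavanone last, before acidic desilylation and neutral debenzylation.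

Key step: step 7

Locants: the flavanone unit uses plain numbers for rings A and C and primed numbers for ring B; the flavone unit uses double-primed numbers for its chromone and triple-primed numbers for its ring B.

Remark on the chemistry: (S)-MeO-F12-BIPHEP (2,2'-bis[bis(3,4,5-trifluorophenyl)phosphino]-6,6'-dimethoxy-1,1'-biphenyl) is taken as the antipode that delivers the aryl group to the Re face of chromone C2, by analogy with (S)-configured atropisomeric bisphosphine–rhodium catalysts in additions to cyclic enones. A trial with 4-methoxyphenylboronic acid and 4 is to confirm this before 15 is committed; the (R)-ligand would be used should the trial show the opposite sense.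

Step 1
Reactants: 1 2',4',6'-trihydroxyacetophenone
Product: 2 1-[2,4-bis(benzyloxy)-6-hydroxyphenyl]ethanone
Conditions: BnBr (2.1 equiv), K2CO3 (2.2 equiv), DMF, 0 °C to rt
Reagents that add atoms: benzyl bromide, BrCc1ccccc1
Why: Williamson etherification should stop at the dibenzyl stage because the last ortho hydroxyl is locked in a hydrogen bond to the acetyl carbonyl and is the least nucleophilic oxygen.

Step 2
Reactants: 2 1-[2,4-bis(benzyloxy)-6-hydroxyphenyl]ethanone
Product: 4 5,7-bis(benzyloxy)-4H-chromen-4-one, via enaminone 3 (not isolated)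
Conditions: Me2NCH(OMe)2, toluene, 95 °C; concentrate; then conc. aq. HCl, CH2Cl2, 40 °C
Reagents that add atoms: N,N-dimethylformamide dimethyl acetal, COC(OC)N(C)C
Why: Enaminone route to chromones: the amide acetal condenses with the methyl ketone to supply C2, and acid then triggers intramolecular oxa-Michael addition of the phenol with loss of dimethylamine to close the pyranone, under conditions too mild to cleave the benzyl ethers.

Step 3
Reactants: 5 4-hydroxybenzaldehyde
Product: 6 4-(methoxymethoxy)benzaldehyde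
Conditions: MOMCl, i-Pr2NEt, CH2Cl2, 0 °C to rt
Reagents that add atoms: chloromethyl methyl ether, COCCl
Why: O-alkylation of the phenol as its MOM acetal masks the acidic hydroxyl, which as a phenoxide would deactivate the aldehyde in the following aldol condensation.

Step 4
Reactants: 2 1-[2,4-bis(benzyloxy)-6-hydroxyphenyl]ethanone; 6 4-(methoxymethoxy)benzaldehyde
Product: 7 (E)-1-[2,4-bis(benzyloxy)-6-hydroxyphenyl]-3-[4-(methoxymethoxy)phenyl]prop-2-en-1-one
Conditions: KOH (50% aq.), EtOH/THF, rt; then cold 1 M HCl to pH 6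
Reagents that add atoms: none
Why: Claisen–Schmidt condensation of the methyl ketone enolate with a non-enolisable aldehyde should give the conjugated E-chalcone after dehydration, with benzyl and MOM ethers inert to hydroxide.

Step 5
Reactants: 7 (E)-1-[2,4-bis(benzyloxy)-6-hydroxyphenyl]-3-[4-(methoxymethoxy)phenyl]prop-2-en-1-one
Product: 9 5,7-bis(benzyloxy)-2-(4-hydroxyphenyl)-4H-chromen-4-one (5,7-di-O-benzylapigenin), via MOM flavone 8 (not isolated)
Conditions: I2 (10 mol %), DMSO, 130 °C; then crude material, HCl (3 M aq.), MeOH/THF, 50 °C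
Reagents that add atoms: none
Why: Iodine-catalysed oxidative cyclisation of a 2'-hydroxychalcone (oxa-Michael closure, alpha-iodination, loss of HI, reoxidation of HI by DMSO) should give the flavone, and acid-catalysed acetal exchange with methanol then removes whatever MOM group remains while the benzyl ethers stay.

Step 6
Reactants: 10 2-bromo-4-chlorophenol; 9 5,7-bis(benzyloxy)-2-(4-hydroxyphenyl)-4H-chromen-4-one
Product: 12 5,7-bis(benzyloxy)-2-[4-({(2-bromo-4-chlorophenoxy)di-tert-butylsilyl}oxy)phenyl]-4H-chromen-4-one, via aryloxysilyl triflate 11 (not isolated)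
Conditions: 10 (1.3 equiv), t-Bu2Si(OTf)2 (1.3 equiv), 2,6-lutidine, CH2Cl2, −20 to 0 °C; then 9 (1.0 equiv), imidazole, DMF, CH2Cl2 distilled off, 50 °C
Reagents that add atoms: di-tert-butylsilyl bis(trifluoromethanesulfonate), CC(C)(C)[Si](OS(=O)(=O)C(F)(F)F)(OS(=O)(=O)C(F)(F)F)C(C)(C)C
Why: Stepwise silyl ether formation: the first triflate is displaced in the cold while the second, flanked by two tert-butyl groups and an aryloxy group, needs heat and imidazole, so the hindered bromophenol goes on first and the valuable flavone phenol second, which should limit the symmetric bis(aryloxy)silanes.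

Step 7
Reactants: 12 5,7-bis(benzyloxy)-2-[4-({(2-bromo-4-chlorophenoxy)di-tert-butylsilyl}oxy)phenyl]-4H-chromen-4-one
Product: 13 5,7-bis(benzyloxy)-2-(6,6-di-tert-butyl-10-chlorodibenzo[d,f][1,3,2]dioxasilepin-2-yl)-4H-chromen-4-one
Conditions: Pd(OAc)2 (5 mol %), P(4-FC6H4)3 (10 mol %), Cs2CO3 (1.5 equiv), CsOPiv (30 mol %), 3 Å MS, p-xylene, 140 °C
Reagents that add atoms: none
Why: Zerovalent palladium inserts into the C–Br bond of the bromochlorophenoxy ring (the future C3'), the O–Si–O bridge holds the aryl–palladium bromide over C3'''–H of flavone ring B, pivalate-assisted concerted metalation–deprotonation gives an eight-membered diarylpalladacycle, and reductive elimination forms the C3'–C3''' bond. The closest known reaction type is the palladium-catalysed intramolecular direct arylation of di-tert-butylsilyl-tethered bis(aryloxy)silanes to dibenzo-dioxasilepines, applied here to a phenol that carries a complete flavone. The seven-membered dioxasilepine ring closes by aryl–aryl reductive elimination, that is by C–C bond formation between two sp2 carbons that the tether holds in a 1,7 relationship. No stereocenter is formed and the bridged biaryl axis is not configurationally stable, so no stereocontrol is needed. Site selectivity for the C–H ortho to O4''' is secured by the one-atom tether, which cannot reach a meta C–H, and by the equivalence of C3''' and C5''' in the para-substituted ring, while selectivity for C–Br over C–Cl is secured by the simple triarylphosphine, which does not activate the electron-rich aryl chloride. The tert-butyl groups shield both Si–O bonds from carbonate, and no base-sensitive stereocenter exists yet at this temperature.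

Step 8
Reactants: 13 5,7-bis(benzyloxy)-2-(6,6-di-tert-butyl-10-chlorodibenzo[d,f][1,3,2]dioxasilepin-2-yl)-4H-chromen-4-one
Product: 14 5,7-bis(benzyloxy)-2-[6,6-di-tert-butyl-10-(4,4,5,5-tetramethyl-1,3,2-dioxaborolan-2-yl)dibenzo[d,f][1,3,2]dioxasilepin-2-yl]-4H-chromen-4-one
Conditions: Pd2(dba)3 (2.5 mol %), XPhos (10 mol %), B2pin2 (1.5 equiv), KOAc (3 equiv), 1,4-dioxane, 100 °C
Reagents that add atoms: bis(pinacolato)diboron, CC1(C)OB(B2OC(C)(C)C(C)(C)O2)OC1(C)C
Why: Miyaura borylation with a bulky dialkylbiarylphosphine should engage the only carbon–halogen bond left, and anhydrous acetate is too weak a base to touch the hindered silylene, the flavone or the benzyl ethers.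

Step 9
Reactants: 14 5,7-bis(benzyloxy)-2-[6,6-di-tert-butyl-10-(4,4,5,5-tetramethyl-1,3,2-dioxaborolan-2-yl)dibenzo[d,f][1,3,2]dioxasilepin-2-yl]-4H-chromen-4-one
Product: 15 [2-(5,7-bis(benzyloxy)-4-oxo-4H-chromen-2-yl)-6,6-di-tert-butyldibenzo[d,f][1,3,2]dioxasilepin-10-yl]boronic acid
Conditions: NaIO4 (3 equiv), NH4OAc (3 equiv), acetone/THF/H2O, rt
Reagents that add atoms: water, O
Why: Oxidative glycol cleavage of the liberated pinacol by periodate pulls the ester hydrolysis to the boronic acid in a near-neutral buffer, where no free phenol is present to be oxidised and the silylene is not attacked.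

Step 10
Reactants: 15 [2-(5,7-bis(benzyloxy)-4-oxo-4H-chromen-2-yl)-6,6-di-tert-butyldibenzo[d,f][1,3,2]dioxasilepin-10-yl]boronic acid; 4 5,7-bis(benzyloxy)-4H-chromen-4-one
Product: 16 (2S)-5,7-bis(benzyloxy)-2-[10-(5,7-bis(benzyloxy)-4-oxo-4H-chromen-2-yl)-6,6-di-tert-butyldibenzo[d,f][1,3,2]dioxasilepin-2-yl]chroman-4-one
Conditions: [Rh(OH)((S)-MeO-F12-BIPHEP)]2 (3 mol % Rh, preformed), 4 (2.5 equiv), CH2Cl2/H2O 10:1, 25 °C, no added base
Reagents that add atoms: none
Why: Hayashi–Miyaura conjugate addition: the aryl group passes from boron to the hydroxo complex of monovalent rhodium, the unsubstituted C2=C3 bond of 4 inserts with the electron-poor atropisomeric bisphosphine directing the aryl group to the Re face of C2 (O1 > C3 > H) so that C2 is formed as S, and water releases the flavanone, while the 2-aryl-substituted enone of the flavone unit is too hindered to insert and the absence of base prevents retro-oxa-Michael racemization.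

Step 11
Reactants: 16 (2S)-5,7-bis(benzyloxy)-2-[10-(5,7-bis(benzyloxy)-4-oxo-4H-chromen-2-yl)-6,6-di-tert-butyldibenzo[d,f][1,3,2]dioxasilepin-2-yl]chroman-4-one
Product: 17 (2S)-5,7-bis(benzyloxy)-2-{3-[5-(5,7-bis(benzyloxy)-4-oxo-4H-chromen-2-yl)-2-hydroxyphenyl]-4-hydroxyphenyl}chroman-4-one
Conditions: HF·pyridine, pyridine, THF, 0 °C to rt
Reagents that add atoms: none
Why: Fluoride-driven Si–O cleavage in an acidic buffer frees both phenols without ever forming the 4'-phenoxide, so the flavanone cannot open to the chalcone and C2 should keep its configuration.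

Step 12
Reactants: 17 (2S)-5,7-bis(benzyloxy)-2-{3-[5-(5,7-bis(benzyloxy)-4-oxo-4H-chromen-2-yl)-2-hydroxyphenyl]-4-hydroxyphenyl}chroman-4-one
Product: 18 (2S)-5,7-dihydroxy-2-{3-[5-(5,7-dihydroxy-4-oxo-4H-chromen-2-yl)-2-hydroxyphenyl]-4-hydroxyphenyl}chroman-4-one (CNP0184920.1)
Conditions: H2 (1 atm), 10% Pd/C, EtOAc/THF, rt, stopped at complete debenzylation
Reagents that add atoms: none
Why: Catalytic hydrogenolysis of the four aryl benzyl ethers under neutral conditions should be faster than reduction of the flavone double bond or the flavanone carbonyl, and neutrality protects the C2 stereocenter.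

Compound list
1 | 2',4',6'-trihydroxyacetophenone | CC(=O)c1c(O)cc(O)cc1O | starting material
2 | 1-[2,4-bis(benzyloxy)-6-hydroxyphenyl]ethanone | CC(=O)c1c(O)cc(OCc2ccccc2)cc1OCc1ccccc1 | intermediate
3 | (E)-1-[2,4-bis(benzyloxy)-6-hydroxyphenyl]-3-(dimethylamino)prop-2-en-1-one | CN(C)/C=C/C(=O)c1c(O)cc(OCc2ccccc2)cc1OCc1ccccc1 | intermediate
4 | 5,7-bis(benzyloxy)-4H-chromen-4-one | O=c1ccoc2cc(OCc3ccccc3)cc(OCc3ccccc3)c12 | intermediate
5 | 4-hydroxybenzaldehyde | O=Cc1ccc(O)cc1 | starting material
6 | 4-(methoxymethoxy)benzaldehyde | COCOc1ccc(C=O)cc1 | intermediate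
7 | (E)-1-[2,4-bis(benzyloxy)-6-hydroxyphenyl]-3-[4-(methoxymethoxy)phenyl]prop-2-en-1-one | O=C(/C=C/c1ccc(OCOC)cc1)c1c(O)cc(OCc2ccccc2)cc1OCc1ccccc1 | intermediate
8 | 5,7-bis(benzyloxy)-2-[4-(methoxymethoxy)phenyl]-4H-chromen-4-one | O=c1cc(-c2ccc(OCOC)cc2)oc2cc(OCc3ccccc3)cc(OCc3ccccc3)c12 | intermediate
9 | 5,7-bis(benzyloxy)-2-(4-hydroxyphenyl)-4H-chromen-4-one | O=c1cc(-c2ccc(O)cc2)oc2cc(OCc3ccccc3)cc(OCc3ccccc3)c12 | intermediate
10 | 2-bromo-4-chlorophenol | Oc1ccc(Cl)cc1Br | starting material
11 | (2-bromo-4-chlorophenoxy)di-tert-butylsilyl trifluoromethanesulfonate | CC(C)(C)[Si](Oc1ccc(Cl)cc1Br)(OS(=O)(=O)C(F)(F)F)C(C)(C)C | intermediate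
12 | 5,7-bis(benzyloxy)-2-[4-({(2-bromo-4-chlorophenoxy)di-tert-butylsilyl}oxy)phenyl]-4H-chromen-4-one | CC(C)(C)[Si](Oc1ccc(Cl)cc1Br)(Oc1ccc(-c2cc(=O)c3c(OCc4ccccc4)cc(OCc4ccccc4)cc3o2)cc1)C(C)(C)C | intermediate
13 | 5,7-bis(benzyloxy)-2-(6,6-di-tert-butyl-10-chlorodibenzo[d,f][1,3,2]dioxasilepin-2-yl)-4H-chromen-4-one | CC(C)(C)[Si]1(C(C)(C)C)Oc2ccc(Cl)cc2-c2cc(-c3cc(=O)c4c(OCc5ccccc5)cc(OCc5ccccc5)cc4o3)ccc2O1 | intermediate
14 | 5,7-bis(benzyloxy)-2-[6,6-di-tert-butyl-10-(4,4,5,5-tetramethyl-1,3,2-dioxaborolan-2-yl)dibenzo[d,f][1,3,2]dioxasilepin-2-yl]-4H-chromen-4-one | CC(C)(C)[Si]1(C(C)(C)C)Oc2ccc(B3OC(C)(C)C(C)(C)O3)cc2-c2cc(-c3cc(=O)c4c(OCc5ccccc5)cc(OCc5ccccc5)cc4o3)ccc2O1 | intermediate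
15 | [2-(5,7-bis(benzyloxy)-4-oxo-4H-chromen-2-yl)-6,6-di-tert-butyldibenzo[d,f][1,3,2]dioxasilepin-10-yl]boronic acid | CC(C)(C)[Si]1(C(C)(C)C)Oc2ccc(B(O)O)cc2-c2cc(-c3cc(=O)c4c(OCc5ccccc5)cc(OCc5ccccc5)cc4o3)ccc2O1 | intermediate
16 | (2S)-5,7-bis(benzyloxy)-2-[10-(5,7-bis(benzyloxy)-4-oxo-4H-chromen-2-yl)-6,6-di-tert-butyldibenzo[d,f][1,3,2]dioxasilepin-2-yl]chroman-4-one | O=C1C[C@@H](c2ccc3c(c2)-c2cc(-c4cc(=O)c5c(OCc6ccccc6)cc(OCc6ccccc6)cc5o4)ccc2O[Si](C(C)(C)C)(C(C)(C)C)O3)Oc2cc(OCc3ccccc3)cc(OCc3ccccc3)c21 | intermediate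
17 | (2S)-5,7-bis(benzyloxy)-2-{3-[5-(5,7-bis(benzyloxy)-4-oxo-4H-chromen-2-yl)-2-hydroxyphenyl]-4-hydroxyphenyl}chroman-4-one | O=C1C[C@@H](c2ccc(O)c(-c3cc(-c4cc(=O)c5c(OCc6ccccc6)cc(OCc6ccccc6)cc5o4)ccc3O)c2)Oc2cc(OCc3ccccc3)cc(OCc3ccccc3)c21 | intermediate
18 | (2S)-5,7-dihydroxy-2-{3-[5-(5,7-dihydroxy-4-oxo-4H-chromen-2-yl)-2-hydroxyphenyl]-4-hydroxyphenyl}chroman-4-one, (2S)-2,3-dihydro-3',3'''-biapigenin | O=C1C[C@@H](c2ccc(O)c(-c3cc(-c4cc(=O)c5c(O)cc(O)cc5o4)ccc3O)c2)Oc2cc(O)cc(O)c21 | target

Total step count: 12 (steps 2, 5 and 6 each join two operations without isolating the intermediate).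
Longest linear sequence: 10 steps (1 → 2 → 7 → 9 → 12 → 13 → 14 → 15 → 16 → 17 → 18; steps 1, 4, 5, 6, 7, 8, 9, 10, 11, 12).

Steps most likely to fail

1. Step 7. The aryl–palladium intermediate may be protodebrominated, an Si–O bond may be cut by base before C–H metalation, or slow insertion into C–Cl may lead to oligomers. The fallback sets out from 9 and returns at 13, and makes the biaryl bond by Suzuki–Miyaura coupling instead of C–H activation.
   - Phenoxide-directed mono-iodination of 9 (BnMe3N+ ICl2−, NaHCO3, CH2Cl2/MeOH, rt) should give 5,7-bis(benzyloxy)-2-(4-hydroxy-3-iodophenyl)-4H-chromen-4-one F1. Only the ionised phenol ring reacts under these conditions, since benzylated ring A would need a Lewis acid.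
   - Coupling of F1 with commercial (5-chloro-2-hydroxyphenyl)boronic acid (Pd(PPh3)4, aq. K2CO3, DME, 80 °C; C–I reacts, C–Cl stays) should give 5,7-bis(benzyloxy)-2-(5'-chloro-2',6-dihydroxybiphenyl-3-yl)-4H-chromen-4-one F2. This is the 2,2'-biphenol with the flavone para to one hydroxyl and chlorine para to the other.
   - Bridging both phenols with t-Bu2Si(OTf)2 and 2,6-lutidine in DMF then gives 13.

2. Step 10. Protodeboronation of 15 may outpace insertion of the electron-rich chromone, or the bulky biaryl nucleophile may be delivered with insufficient facial discrimination. The fallback sets out from 15 and 4 and returns at 16, and obtains the stereocenter by resolution instead of asymmetric catalysis.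
   - The more active ligand-free diene complex [RhOH(cod)]2 in 1,4-dioxane/H2O at 40 °C should give racemic 16.
   - Preparative chromatography on a polysaccharide-carbamate chiral stationary phase then separates 16 from the (2R)-enantiomer of 16 F3.
   - F3 can be returned to the racemate with a trace of amine base through the ring-opened chalcone and separated again.

3. Step 12. Over-reduction on the palladium surface may occur before the last benzyl ether is gone: saturation of the C2''=C3'' bond of the flavone unit, or hydrogenolysis of the benzylic C2–O1 bond or the C4 carbonyl of the flavanone. The fallback sets out from 17 and returns at 18 directly, using non-reductive Lewis-acid debenzylation.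
   - Conditions are BCl3 with pentamethylbenzene as benzyl-cation scavenger in CH2Cl2 at −78 °C, quenched cold with MeOH.
   - No hydrogen or metal surface is involved, and the low temperature and O-borylation of the 4'-phenol should suppress ionisation of the C2–O1 bond.

Further compounds
F1 | step 7 | 5,7-bis(benzyloxy)-2-(4-hydroxy-3-iodophenyl)-4H-chromen-4-one | O=c1cc(-c2ccc(O)c(I)c2)oc2cc(OCc3ccccc3)cc(OCc3ccccc3)c12
F2 | step 7 | 5,7-bis(benzyloxy)-2-(5'-chloro-2',6-dihydroxybiphenyl-3-yl)-4H-chromen-4-one | O=c1cc(-c2ccc(O)c(-c3cc(Cl)ccc3O)c2)oc2cc(OCc3ccccc3)cc(OCc3ccccc3)c12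
F3 | step 10 | (2R)-5,7-bis(benzyloxy)-2-[10-(5,7-bis(benzyloxy)-4-oxo-4H-chromen-2-yl)-6,6-di-tert-butyldibenzo[d,f][1,3,2]dioxasilepin-2-yl]chroman-4-one | O=C1C[C@H](c2ccc3c(c2)-c2cc(-c4cc(=O)c5c(OCc6ccccc6)cc(OCc6ccccc6)cc5o4)ccc2O[Si](C(C)(C)C)(C(C)(C)C)O3)Oc2cc(OCc3ccccc3)cc(OCc3ccccc3)c21
F0 | step 12 | none | none
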